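One percentage point of J can still be lost to Q: we read Q, which holds two G, as a J that has met one more G, so J should wear away in proportion to [G], pseudo-first-order in J if [G] is taken at its charge.

| flask | G | X | temperature | remark | time |
|---|---|---|---|---|---|
| elm | 0.10 M | 0.070 M | −15 °C | run made earlier |  |
| cedar | 0.050 M | 0.070 M | 0 °C | run made earlier |  |
| maple | 0.075 M | 0.070 M | −15 °C | run made earlier |  |
| birch | 0.10 M | 0.11 M | 0 °C | run made earlier |  |
| west | 0.10 M | 0.0700 M | 0 °C | everything together at the start | 25 h |
| south | 0.10 M | 0.0700 M (fed, over 20 h) | 0 °C | all else is in the flask from the start; the feed brings no volume worth counting | 25 h |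
| north-east | 0.10 M | 0.0700 M (fed, over 20 h) |  | the addition at −30 °C, then warmed to 0 °C; the feed brings no volume worth counting | 25 h |
| east | 0.10 M (fed, over 20 h) | 0.0700 M | 0 °C | all else is in the flask from the start; the feed brings no volume worth counting | 25 h |

| run | time / h | J / % | Q / % |
|---|---|---|---|
| elm | 8.00 | 0 | 0 |
| elm | 15.0 | 0 | 0.1 |
| elm | 25.0 | 1.1 | 0.3 |
| elm | 30.0 | 0.3 | 0 |
| cedar | 1.50 | 0.5 | 0.4 |
| cedar | 4.00 | 0.3 | 0 |
| cedar | 8.00 | 0.5 | 0.9 |
| cedar | 20.0 | 3.6 | 0.2 |
| maple | 3.00 | 0 | 0 |
| maple | 8.00 | 0 | 0.1 |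
| maple | 15.0 | 0.3 | 0 |
| maple | 40.0 | 1.4 | 0 |
| birch | 2.50 | 0 | 0.1 |
| birch | 8.00 | 1.9 | 0.4 |
| birch | 12.0 | 2.1 | 0 |
| birch | 20.0 | 6.6 | 1.4 |

(scatter of a reading: 0.5 percentage points)

- percentages count the G that a species holds: one Q counts as two

1. which flask leads in share of J in J plus Q ("all alike" within 1.5 percentage points) (west / south / north-east / east / all alike)
2. share of J in J plus Q at the end, west
3. share of J in J plus Q at the end, south
4. share of J in J plus Q at the end, north-east
5. share of J in J plus Q at the end, east

So Q over J should grow with [G] and with the hours J has stood. We call Q over J, per molar of charged G and per hour since the start, the wear 0.0952 /M/h, read from the last birch and cedar readings together. It is rough: each Q reading carries 0.5 percentage points, against 1.4% and 0.2%.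

For west, J's clock is the whole 25 h, so Q over J comes to 0.238 and the share to 80.8%. Elm still read J 0% at 15.0 h and −15 °C, so we count no J during the colder addition of north-east. Its clock is then 5.00 h, Q over J 0.0476, and the share 95.5%. We therefore put north-east ahead of west and place south and east between them.

The forecast gives west 83%, south 78%, north-east 82% and east 86%, leads with east, and holds that “North-east, fed cold, makes most of its product after warming, so it resembles west”; our reckoning parts from it there.

The lead goes to north-east, at 97.1%, against 87.6% in west, 90.5% in south and 91.0% in east.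

    G → Z (k = 4.70 × 10⁻⁶ /s, Ea = 101 kJ/mol)
    X + Z → J (k = 1.10 × 10⁻⁴ /M/s, Ea = 66.0 kJ/mol)
    G + J → Q (k = 2.50 × 10⁻⁵ /M/s, Ea = 74.0 kJ/mol)
    Z → L (k = 2.20 × 10⁻⁵ /s, Ea = 81.0 kJ/mol)
    (constants at 0 °C)

At 20.0 h, the change of temperature, north-east held J 0%; at 25.0 h it held J 0.485% and Q 0.0147%, with G 91.8%. Carried to a neighbour of west charged with 0.040 M of G, our wear of 0.0952 /M/h gives a share of 91.3%, and the neighbour holds 94.7%.

(The runs are calculated for an exercise; the scatter is artificial.)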